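**Retrosynthetic overview**
1. The C12 acid is traced back to the C7 isopropenyl group (allylic oxidation) and the C9 ester to diol 10; the C9 carbinol comes from a C9 ketone.
2. Ring A is disconnected by a formal [3+3] annulation: a 2-(phenylsulfonyl)allyl unit (C1–C3) is joined to a monocyclic ring-B precursor through C1–C10 (enolate SN2′ allylation) and C3–C4 (ketyl–olefin closure) in one pot.
3. Enabling feature: C10 is flanked by the oxygenated C9 of ring B and C4 bears the tertiary OH. With both raised to ketones, C10 is a regiodefined enolate carbon and C4 a ketyl carbon, 1,3-related across C5, so only the three CH2 groups C1–C3 are missing.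
4. Ring B and C7 are bought as (R)-carvone; C5 (cuprate addition), C10 and C4 (key step) and C9 (thermodynamic reduction) are relayed from C7.
5. Ring order: B (bought), then A (step 3); the temporary sulfone on C2 leaves in the same step that reduces C9.

Key step: step 3

Remark: eudesmane numbering is used for all intermediates (ring B = C5–C10, ring A = C1–C5 and C10, side chain C11–C13, C14 on C10, C15 on C4); (S)-3-methylpentanoic acid and 2,3-bis(phenylsulfonyl)prop-1-ene are taken as purchasable.

**Step 1**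
Reactants: 1 (R)-(−)-carvone; 2 ethyl vinyl ether
Product: 4 tert-butyl{[(3R,5R)-3-(1-ethoxyethenyl)-2-methyl-5-(prop-1-en-2-yl)cyclohex-1-en-1-yl]oxy}dimethylsilane, via lithium enolate 3 (not isolated)
Conditions: 2, t-BuLi, THF, −78 → 0 °C; CuI, −78 °C; then 1, −78 → −40 °C; TBSCl, DMPU, Et3N, −78 °C → rt
Reagents that add atoms: tert-butyldimethylsilyl chloride, CC(C)(C)[Si](C)(C)Cl
Why: Conjugate addition of an α-alkoxyvinyl cuprate (acetyl anion equivalent) to the enone should occur by axial attack at C5 anti to the C7 isopropenyl group, setting C5, and O-silylation traps the regiodefined C9–C10 enolate.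

**Step 2**
Reactants: 4 silyl enol ether with 1-ethoxyvinyl group
Product: 5 1-[(1R,5R)-3-(tert-butyldimethylsilyloxy)-2-methyl-5-(prop-1-en-2-yl)cyclohex-2-en-1-yl]ethan-1-one
Conditions: oxalic acid (cat.), THF/H2O, 0 °C
Reagents that add atoms: water, O
Why: Acid-catalysed enol ether hydrolysis; the 1-alkoxyvinyl group is protonated at its free CH2 far faster than the tetrasubstituted TBS enol ether, so only the C4 acetyl group should be unmasked and C5 is untouched.

**Step 3**
Reactants: 5 acetyl silyl enol ether; 6 2,3-bis(phenylsulfonyl)prop-1-ene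
Product: 9 (3R,4aR,5R,8aS)-5-hydroxy-5,8a-dimethyl-7-(phenylsulfonyl)-3-(prop-1-en-2-yl)octahydronaphthalen-1(2H)-one (C2 epimers), via TAS enolate 7 (not isolated), via vinyl sulfone diketone 8 (not isolated)
Conditions: TASF, 6, THF, −78 → −40 °C; then SmI2, t-BuOH, THF, −78 → 0 °C (one pot)
Reagents that add atoms: none
Why: Proposed new method: fluoride cleaves the silyl enol ether to the regiodefined C9–C10 enolate 7, which adds to the terminal CH2 of 6 and expels benzenesulfinate (SN2′) to give 8 with C1 on C10; SmI2 then reduces the C4 methyl ketone to its ketyl, which adds to the free terminus C3 of the 2-sulfonylallyl unit, and the α-sulfonyl radical is reduced and protonated. The closest known reaction types are fluoride-mediated regiospecific alkylation of silyl enol ethers with 2-sulfonylallyl electrophiles and SmI2 ketyl–olefin reductive cyclization onto α,β-unsaturated esters, nitriles and sulfones; new are their merger in one flask and the endo mode on a 2-sulfonylallyl acceptor. Ring A closes 6-endo-trig (C4 ketyl onto C3=C2) as a trans-fused chair. C10 is set in the alkylation by attack on the α face, anti to the pseudoaxial C5 acetyl group; C4 is set in the chair transition state, where the bulky Sm(III)-bound oxygen should take the equatorial (α) site and the methyl the axial (β) site; C2 forms as a mixture and is erased in step 4. The step needs the C4 ketone to react in preference to the C9 ketone and C3 in preference to C2: a C9 ketyl could only close 5-endo or 4-exo, and the sulfone polarises the alkene so that the nucleophilic ketyl attacks the unsubstituted CH2. The alkylation must also outrun proton transfer between the enolate and the free acetyl group, which the very reactive allyl sulfone acceptor at −78 °C should secure.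

**Step 4**
Reactants: 9 sulfonyl ketol
Product: 10 (1S,3R,4aR,5R,8aS)-5,8a-dimethyl-3-(prop-1-en-2-yl)decahydronaphthalene-1,5-diol
Conditions: Li, NH3(l)/THF, t-BuOH, −78 → −33 °C; NH4Cl
Reagents that add atoms: none
Why: Dissolving-metal reduction should cleave the C2–S bond (reductive desulfonylation) and reduce the C9 ketone under thermodynamic control to the equatorial 9β-alcohol, since an axial 9α-OH would be syn-diaxial to the axial C7 isopropenyl group; the isolated 1,1-disubstituted alkene is not expected to be reduced.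

**Step 5**
Reactants: 10 diol; 11 (S)-3-methylpentanoic acid
Product: 12 (1S,3R,4aR,5R,8aS)-5-hydroxy-5,8a-dimethyl-3-(prop-1-en-2-yl)decahydronaphthalen-1-yl (3S)-3-methylpentanoate
Conditions: DCC, DMAP, CH2Cl2, 0 °C → rt
Reagents that add atoms: none
Why: Steglich esterification should acylate the secondary equatorial C9 hydroxyl only, the tertiary C4 hydroxyl being too hindered; the acid stereocenter is β to the carbonyl and cannot epimerise.

**Step 6**
Reactants: 12 ester
Product: 13 (1S,3R,4aR,5R,8aS)-5-hydroxy-3-(3-hydroxyprop-1-en-2-yl)-5,8a-dimethyldecahydronaphthalen-1-yl (3S)-3-methylpentanoate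
Conditions: SeO2 (cat.), t-BuOOH, CH2Cl2, rt
Reagents that add atoms: selenium dioxide, O=[Se]=O (catalytic oxygen carrier); tert-butyl hydroperoxide, CC(C)(C)OO
Why: Selenium dioxide allylic oxidation (ene reaction, then [2,3]-sigmatropic shift) of the only alkene should hydroxylate the isopropenyl methyl group; no stereocenter is formed.

**Step 7**
Reactants: 13 allylic alcohol
Product: 15 2-[(2R,4S,4aS,8R,8aR)-8-hydroxy-4a,8-dimethyl-4-{[(3S)-3-methylpentanoyl]oxy}decahydronaphthalen-2-yl]prop-2-enoic acid, via enal 14 (not isolated)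
Conditions: TEMPO (cat.), PhI(OAc)2, CH2Cl2, rt; then NaClO2, NaH2PO4, 2-methyl-2-butene, t-BuOH/H2O, 0 °C → rt
Reagents that add atoms: sodium chlorite, [Na+].[O-]Cl=O
Why: Oxoammonium oxidation of the primary allylic alcohol to the enal followed by Pinnick oxidation should give the acrylic acid without affecting the tertiary alcohol, the ester or any stereocenter.

**Compound list**
1 | (R)-(−)-carvone, (5R)-2-methyl-5-(prop-1-en-2-yl)cyclohex-2-en-1-one | C=C(C)[C@H]1CC(=O)C(C)=CC1 | starting material
2 | ethyl vinyl ether | C=COCC | starting material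
3 | lithium (3R,5R)-3-(1-ethoxyethenyl)-2-methyl-5-(prop-1-en-2-yl)cyclohex-1-en-1-olate | C=C(C)[C@H]1CC([O-])=C(C)[C@H](C(=C)OCC)C1.[Li+] | intermediate (not isolated)
4 | tert-butyl{[(3R,5R)-3-(1-ethoxyethenyl)-2-methyl-5-(prop-1-en-2-yl)cyclohex-1-en-1-yl]oxy}dimethylsilane (C5 substituent trans to isopropenyl) | C=C(C)[C@H]1CC(O[Si](C)(C)C(C)(C)C)=C(C)[C@H](C(=C)OCC)C1 | intermediate
5 | 1-[(1R,5R)-3-(tert-butyldimethylsilyloxy)-2-methyl-5-(prop-1-en-2-yl)cyclohex-2-en-1-yl]ethan-1-one | C=C(C)[C@H]1CC(O[Si](C)(C)C(C)(C)C)=C(C)[C@H](C(C)=O)C1 | intermediate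
6 | 2,3-bis(phenylsulfonyl)prop-1-ene | C=C(CS(=O)(=O)c1ccccc1)S(=O)(=O)c1ccccc1 | starting material
7 | tris(dimethylamino)sulfonium (3R,5R)-3-acetyl-2-methyl-5-(prop-1-en-2-yl)cyclohex-1-en-1-olate | C=C(C)[C@H]1CC([O-])=C(C)[C@H](C(C)=O)C1.CN(C)[S+](N(C)C)N(C)C | intermediate (not isolated)
8 | (2S,3R,5R)-3-acetyl-2-methyl-2-[2-(phenylsulfonyl)prop-2-en-1-yl]-5-(prop-1-en-2-yl)cyclohexan-1-one | C=C(C)[C@H]1CC(=O)[C@@](C)(CC(=C)S(=O)(=O)c2ccccc2)[C@H](C(C)=O)C1 | intermediate (not isolated)
9 | (3R,4aR,5R,8aS)-5-hydroxy-5,8a-dimethyl-7-(phenylsulfonyl)-3-(prop-1-en-2-yl)octahydronaphthalen-1(2H)-one, trans-fused, 4α-OH, C2 epimers | C=C(C)[C@H]1CC(=O)[C@@]2(C)CC(S(=O)(=O)c3ccccc3)C[C@@](C)(O)[C@@H]2C1 | intermediate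
10 | (1S,3R,4aR,5R,8aS)-5,8a-dimethyl-3-(prop-1-en-2-yl)decahydronaphthalene-1,5-diol (4α,9β-diol) | C=C(C)[C@H]1C[C@H](O)[C@@]2(C)CCC[C@@](C)(O)[C@@H]2C1 | intermediate
11 | (S)-3-methylpentanoic acid | OC(=O)C[C@@H](C)CC | starting material
12 | (1S,3R,4aR,5R,8aS)-5-hydroxy-5,8a-dimethyl-3-(prop-1-en-2-yl)decahydronaphthalen-1-yl (3S)-3-methylpentanoate | C=C(C)[C@H]1C[C@H](OC(=O)C[C@@H](C)CC)[C@@]2(C)CCC[C@@](C)(O)[C@@H]2C1 | intermediate
13 | (1S,3R,4aR,5R,8aS)-5-hydroxy-3-(3-hydroxyprop-1-en-2-yl)-5,8a-dimethyldecahydronaphthalen-1-yl (3S)-3-methylpentanoate | C=C(CO)[C@H]1C[C@H](OC(=O)C[C@@H](C)CC)[C@@]2(C)CCC[C@@](C)(O)[C@@H]2C1 | intermediate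
14 | (1S,3R,4aR,5R,8aS)-5-hydroxy-5,8a-dimethyl-3-(3-oxoprop-1-en-2-yl)decahydronaphthalen-1-yl (3S)-3-methylpentanoate | C=C(C=O)[C@H]1C[C@H](OC(=O)C[C@@H](C)CC)[C@@]2(C)CCC[C@@](C)(O)[C@@H]2C1 | intermediate (not isolated)
15 | 2-[(2R,4S,4aS,8R,8aR)-8-hydroxy-4a,8-dimethyl-4-{[(3S)-3-methylpentanoyl]oxy}decahydronaphthalen-2-yl]prop-2-enoic acid (4R,5R,7R,9S,10S in eudesmane numbering) | C=C(C(=O)O)[C@H]1C[C@H](OC(=O)C[C@@H](C)CC)[C@@]2(C)CCC[C@@](C)(O)[C@@H]2C1 | target

**Step count and risks**
Total steps: 7. Longest linear sequence: 7 steps (1 to 15).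

Steps most likely to fail:

1. Step 3 (proposed new method). The ketyl may fail to close in the 6-endo sense: the vinyl sulfone could be reduced directly by SmI2, or the C4 ketyl could simply be reduced to the alcohol. Facial selectivity at C4 may be poor, and the enolate may equilibrate by proton transfer before it is alkylated. The fallback uses known chemistry, sets out from 4 and returns at 10. With the acetyl group still masked, 4 is converted by TASF into its enolate and alkylated with excess 1,3-diiodopropane, anti to the C5 substituent, to give (2S,3R,5R)-3-(1-ethoxyethenyl)-2-(3-iodopropyl)-2-methyl-5-(prop-1-en-2-yl)cyclohexan-1-one F1. The C9 ketone is taken out of play by NaBH4 reduction, and an oxalic acid work-up unmasks the acetyl group, giving 1-[(1R,2S,5R)-3-hydroxy-2-(3-iodopropyl)-2-methyl-5-(prop-1-en-2-yl)cyclohexyl]ethan-1-one F2 (C9 epimers). An intramolecular SmI2/HMPA Barbier reaction, which now has only the C4 ketone to attack, closes ring A to (3R,4aR,5R,8aS)-5,8a-dimethyl-3-(prop-1-en-2-yl)decahydronaphthalene-1,5-diol F3 (C9 epimers). Dess–Martin oxidation of the secondary alcohol gives (3R,4aR,5R,8aS)-5-hydroxy-5,8a-dimethyl-3-(prop-1-en-2-yl)octahydronaphthalen-1(2H)-one F4, and Li/NH3/t-BuOH reduction of F4 delivers 10. The C4 configuration from the Barbier closure is not secured by precedent either and would have to be confirmed at F3.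

2. Step 4. Desulfonylation may be incomplete because the sulfone is deprotonated at its α-carbon, the aryl–sulfur bond may cleave instead of the alkyl–sulfur bond, or the isopropenyl group may be over-reduced. The fallback sets out from 9 and returns at 10, and separates the two reductions. An equilibrating Meerwein–Ponndorf–Verley reduction (Al(Oi-Pr)3, i-PrOH, reflux) should give the equatorial alcohol (1S,3R,4aR,5R,8aS)-5,8a-dimethyl-7-(phenylsulfonyl)-3-(prop-1-en-2-yl)decahydronaphthalene-1,5-diol F5. Sodium amalgam (Na2HPO4, MeOH) then removes the sulfone from F5 to give 10.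

3. Step 6. The selenium ene reaction may abstract the tertiary C7–H instead of the methyl hydrogen, or over-oxidation may give mixtures. The fallback sets out from 12 and returns at 14. Ene-type allylic chlorination with hypochlorous acid (Ca(OCl)2, solid CO2, CH2Cl2/H2O) gives (1S,3R,4aR,5R,8aS)-3-(3-chloroprop-1-en-2-yl)-5-hydroxy-5,8a-dimethyldecahydronaphthalen-1-yl (3S)-3-methylpentanoate F6. Oxidation of F6 with N-methylmorpholine N-oxide (Ganem/Kornblum type) gives enal 14, which is carried through the Pinnick stage of step 7 to 15.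

**Further compounds**
F1 | step 3 | (2S,3R,5R)-3-(1-ethoxyethenyl)-2-(3-iodopropyl)-2-methyl-5-(prop-1-en-2-yl)cyclohexan-1-one | C=C(C)[C@H]1CC(=O)[C@@](C)(CCCI)[C@H](C(=C)OCC)C1
F2 | step 3 | 1-[(1R,2S,5R)-3-hydroxy-2-(3-iodopropyl)-2-methyl-5-(prop-1-en-2-yl)cyclohexyl]ethan-1-one (C9 epimers) | C=C(C)[C@H]1CC(O)[C@@](C)(CCCI)[C@H](C(C)=O)C1
F3 | step 3 | (3R,4aR,5R,8aS)-5,8a-dimethyl-3-(prop-1-en-2-yl)decahydronaphthalene-1,5-diol (C9 epimers) | C=C(C)[C@H]1CC(O)[C@@]2(C)CCC[C@@](C)(O)[C@@H]2C1
F4 | step 3 | (3R,4aR,5R,8aS)-5-hydroxy-5,8a-dimethyl-3-(prop-1-en-2-yl)octahydronaphthalen-1(2H)-one | C=C(C)[C@H]1CC(=O)[C@@]2(C)CCC[C@@](C)(O)[C@@H]2C1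
F5 | step 4 | (1S,3R,4aR,5R,8aS)-5,8a-dimethyl-7-(phenylsulfonyl)-3-(prop-1-en-2-yl)decahydronaphthalene-1,5-diol (C2 epimers) | C=C(C)[C@H]1C[C@H](O)[C@@]2(C)CC(S(=O)(=O)c3ccccc3)C[C@@](C)(O)[C@@H]2C1
F6 | step 6 | (1S,3R,4aR,5R,8aS)-3-(3-chloroprop-1-en-2-yl)-5-hydroxy-5,8a-dimethyldecahydronaphthalen-1-yl (3S)-3-methylpentanoate | C=C(CCl)[C@H]1C[C@H](OC(=O)C[C@@H](C)CC)[C@@]2(C)CCC[C@@](C)(O)[C@@H]2C1
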